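**Retrosynthetic overview**

1. The δ-lactone is made last by cutting two of its ring bonds at once, the carbonyl–spiro bond C2′–C3′ and the C5′–C6′ bond. This is a formal [3+3] union of spiro vinylcyclopropane 10 (spiro C, CH2, CH–isopropenyl) with 4-isopropyl-1,3-dioxol-2-one 13 (C(=O)–O–CH, already bonded to the isobutyryl carbon); every atom of both partners is kept.
2. Enabling feature: the spiro carbon C5 is α to the cyclopentanone carbonyl C6, and C5′, two bonds away in the oxanone ring, carries the isopropenyl group. These are the two ends of a ketone-acceptor/vinyl-donor cyclopropane, which zerovalent palladium opens with strain release to an enolate/π-allyl zwitterion. The O1′–C2′(=O) and C6′H–C(=O)iPr part of the ring is a ring-opened enediol carbonate.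
3. C6′ (α to the isobutyryl ketone, the only epimerisable centre) is reset at the end by kinetic protonation, so the key step need not control it.
4. 10 comes from bicyclic keto lactone 7 and isoprene dibromide 8. 7 comes from a Dieckmann closure of lactone ester 5 and C-methylation. 5 comes from (R)-α-terpineol 1 (oxidative cleavage, haloform reaction), which supplies C3a and the gem-dimethyl lactone.
5. Order of ring formation: γ-lactone (step 1), cyclopentanone (step 4), temporary cyclopropane (step 6), δ-lactone (step 8).

Key step: step 8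

Remark: 14 is drawn as the 5′,6′-trans epimer expected from the ring closure; because step 9 resets C6′, the cis epimer or a mixture would serve equally; 8 and 11 are taken as purchasable.

**Route**

Step 1
Reactants: 1 (R)-(+)-α-terpineol, 2-[(1R)-4-methylcyclohex-3-en-1-yl]propan-2-ol
Product: 3 (4R)-5,5-dimethyl-4-(3-oxobutyl)oxolan-2-one, via hydroxy keto acid 2 (not isolated)
Conditions: RuCl3·H2O (2 mol%), NaIO4 (4 equiv), MeCN/EtOAc/H2O, 0 °C to rt; acidic work-up
Reagents that add atoms: sodium periodate, [Na+].[O-]I(=O)(=O)=O
Why: Oxidative cleavage of the trisubstituted ring alkene by RuO4 formed in situ should give a methyl ketone and a carboxylic acid, and the γ-hydroxy acid 2 should lactonise with the tertiary alcohol; the stereocentre (later C3a) is not touched.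

Step 2
Reactants: 3 (4R)-5,5-dimethyl-4-(3-oxobutyl)oxolan-2-one
Product: 4 3-[(3R)-2,2-dimethyl-5-oxooxolan-3-yl]propanoic acid
Conditions: NaOCl (aq., 3.3 equiv), NaOH, dioxane/H2O, 0 °C to rt; then HCl to pH 1
Reagents that add atoms: sodium hydroxide, [Na+].[OH-]
Why: Haloform reaction of the methyl ketone, the classical degradation to the acid one carbon shorter; the CH3 group is halogenated much faster than the CH2 on the other side of the ketone.

Step 3
Reactants: 4 3-[(3R)-2,2-dimethyl-5-oxooxolan-3-yl]propanoic acid
Product: 5 methyl 3-[(3R)-2,2-dimethyl-5-oxooxolan-3-yl]propanoate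
Conditions: MeI, K2CO3, DMF, rt
Reagents that add atoms: iodomethane, CI
Why: O-Alkylation of the carboxylate (SN2 on MeI) under conditions that leave the lactone closed.

Step 4
Reactants: 5 methyl 3-[(3R)-2,2-dimethyl-5-oxooxolan-3-yl]propanoate
Product: 6 (3aR,6aR)-3,3-dimethyltetrahydro-1H-cyclopenta[c]furan-1,6(6aH)-dione
Conditions: LiN(SiMe3)2 (2.2 equiv), THF, −78 °C to 0 °C; aq. HCl work-up
Reagents that add atoms: none
Why: Dieckmann condensation: the lactone α-CH2 is several pKa units more acidic than the ester α-CH2, so its enolate should form and close 5-exo-trig on the methyl ester, the product being held as its β-dicarbonyl enolate; the five-five ring fusion can only be cis.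

Step 5
Reactants: 6 (3aR,6aR)-3,3-dimethyltetrahydro-1H-cyclopenta[c]furan-1,6(6aH)-dione
Product: 7 (3aR,6aR)-3,3,6a-trimethyltetrahydro-1H-cyclopenta[c]furan-1,6(6aH)-dione
Conditions: MeI, K2CO3, acetone, 40 °C
Reagents that add atoms: iodomethane, CI
Why: C-Alkylation of a cyclic β-keto lactone enolate; MeI can only enter on the face of 3a-H because a trans-fused bicyclo[3.3.0] skeleton is too strained, which sets the 6a quaternary centre.

Step 6
Reactants: 7 (3aR,6aR)-3,3,6a-trimethyltetrahydro-1H-cyclopenta[c]furan-1,6(6aH)-dione; 8 (E)-1,4-dibromo-2-methylbut-2-ene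
Product: 10 (3aR,6aR)-3,3,6a-trimethyl-2′-(prop-1-en-2-yl)tetrahydrospiro[cyclopenta[c]furan-5,1′-cyclopropane]-1,6-dione (mixture of diastereomers at the two new cyclopropane carbons), via allylic bromide 9 (not isolated)
Conditions: LiN(SiMe3)2 (1.05 equiv), THF, −78 °C; 8 (1.5 equiv), −78 °C to 0 °C; then NaN(SiMe3)2 (1.1 equiv), −78 °C to rt
Reagents that add atoms: none
Why: Double alkylation of a ketone with a 1,4-dihalobut-2-ene (the standard vinylcyclopropane synthesis): C5, the only enolisable carbon, should first displace the more reactive prenyl-type CH2Br next to CH=, then the second enolate closes 3-exo in an SN2′ manner; the configuration of both new centres is irrelevant because step 8 erases them.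

Step 7
Reactants: 11 1-hydroxy-3-methylbutan-2-one
Product: 13 4-(propan-2-yl)-1,3-dioxol-2-one, via imidazolide 12 (not isolated)
Conditions: CDI (1.1 equiv), CH2Cl2, rt; then DBU (10 mol%), 40 °C
Reagents that add atoms: 1,1′-carbonyldiimidazole, O=C(n1ccnc1)n1ccnc1
Why: Acyloin to 1,3-dioxol-2-one conversion: O-acylation by CDI, then base-promoted enolisation towards the doubly activated O–CH2 and 5-exo-trig attack of the enol oxygen on the acyl imidazole.

Step 8
Reactants: 10 spiro vinylcyclopropane (as above); 13 4-(propan-2-yl)-1,3-dioxol-2-one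
Product: 14 (3aR,5R,6aR,5′S,6′R)-3,3,6a-trimethyl-6′-(2-methylpropanoyl)-5′-(prop-1-en-2-yl)tetrahydrospiro[cyclopenta[c]furan-5,3′-oxane]-1,2′,6-trione (the 6′-epimer of the target)
Conditions: Pd2(dba)3·CHCl3 (2.5 mol%), dppe (6 mol%), 13 (2 equiv), toluene, 50 °C
Reagents that add atoms: none
Why: Proposed new method: zerovalent palladium opens the strained, ketone-activated vinylcyclopropane of 10 (both cyclopropane stereocentres are erased) to a zwitterion of the C5 cyclopentanone enolate and a 2-methyl-π-allylpalladium cation; the enolate carbon attacks the carbonate carbonyl of 13, the dioxolone ring opens to the enolate of an α-acyloxy ketone, and this carbon closes on the internal allyl terminus, forming the δ-lactone by 6-exo attack on the π-allyl unit and leaving the isopropenyl group. The closest known reaction types are the palladium-catalysed formal [3+2] and [3+3] cycloadditions of vinylcyclopropanes with partners that are first attacked by the enolate and then attack the allyl unit, and the ring-opening acyl transfer from 1,3-dioxol-2-ones to nucleophiles such as amines. The spiro centre is set in the C-acylation, which should take the convex face of the cis-fused bicycle (the face of 3a-H and 6a-CH3, away from the γ-lactone ring and its gem-dimethyl group). C5′ is set under Curtin–Hammett control, since the allyl faces exchange through the σ-allyl at the CH2 terminus: in the half-chair closure the allyl unit and the ring CH2 on the spiro carbon sit equatorial and the ring ketone axial (smaller, and with its dipole turned away from the ester carbonyl), which places isopropenyl cis to that CH2 (5′S). C6′ should come out mainly trans to isopropenyl (both substituents equatorial) and is reset in step 9, so its outcome here is not critical. The step needs C- rather than O-acylation and closure through the CH rather than the C(iPr) end of the enediolate; O-acylation and the acyl shift between the two enediolate oxygens are reversible, and only the CH carbon can reach the allyl terminus through a six-membered transition state without building a quaternary centre next to C5′.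

Step 9
Reactants: 14 6′-epimer of the target (as above)
Product: 16 (3aR,5R,6aR,5′S,6′S)-3,3,6a-trimethyl-6′-(2-methylpropanoyl)-5′-(prop-1-en-2-yl)tetrahydrospiro[cyclopenta[c]furan-5,3′-oxane]-1,2′,6-trione (CNP0216954.2), via lithium enolate 15 (not isolated)
Conditions: LiN(SiMe3)2 (1.1 equiv), THF, −78 °C; then cannulated into AcOH (5 equiv)/THF, −78 °C
Reagents that add atoms: none
Why: Kinetic protonation of an exocyclic enolate (contra-thermodynamic, least-hindered approach): C6′–H is the only readily removed proton, both C6′ epimers give the same enolate 15, and the acid should deliver the proton to the face opposite the neighbouring isopropenyl group, which leaves the isobutyryl group cis to it (6′S).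

**Compound list**

1 | (R)-(+)-α-terpineol | CC1=CC[C@@H](CC1)C(C)(C)O | starting material
2 | (3R)-3-(2-hydroxypropan-2-yl)-6-oxoheptanoic acid (not isolated) | CC(=O)CC[C@H](CC(=O)O)C(C)(C)O | intermediate
3 | (4R)-5,5-dimethyl-4-(3-oxobutyl)oxolan-2-one | CC(=O)CC[C@@H]1CC(=O)OC1(C)C | intermediate
4 | 3-[(3R)-2,2-dimethyl-5-oxooxolan-3-yl]propanoic acid | OC(=O)CC[C@@H]1CC(=O)OC1(C)C | intermediate
5 | methyl 3-[(3R)-2,2-dimethyl-5-oxooxolan-3-yl]propanoate | COC(=O)CC[C@@H]1CC(=O)OC1(C)C | intermediate
6 | (3aR,6aR)-3,3-dimethyltetrahydro-1H-cyclopenta[c]furan-1,6(6aH)-dione | C1C[C@H]2C(C)(C)OC(=O)[C@H]2C1=O | intermediate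
7 | (3aR,6aR)-3,3,6a-trimethyltetrahydro-1H-cyclopenta[c]furan-1,6(6aH)-dione | C1C[C@H]2C(C)(C)OC(=O)[C@@]2(C)C1=O | intermediate
8 | (E)-1,4-dibromo-2-methylbut-2-ene | BrC/C=C(\C)CBr | starting material
9 | (3aR,6aR)-5-[(2E)-4-bromo-3-methylbut-2-en-1-yl]-3,3,6a-trimethyltetrahydro-1H-cyclopenta[c]furan-1,6(6aH)-dione, C5 epimers (not isolated) | BrC/C(C)=C/CC1C[C@H]2C(C)(C)OC(=O)[C@@]2(C)C1=O | intermediate
10 | (3aR,6aR)-3,3,6a-trimethyl-2′-(prop-1-en-2-yl)tetrahydrospiro[cyclopenta[c]furan-5,1′-cyclopropane]-1,6-dione, diastereomer mixture at the cyclopropane | C=C(C)C1CC12C[C@H]3C(C)(C)OC(=O)[C@@]3(C)C2=O | intermediate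
11 | 1-hydroxy-3-methylbutan-2-one | CC(C)C(=O)CO | starting material
12 | 3-methyl-2-oxobutyl 1H-imidazole-1-carboxylate (not isolated) | CC(C)C(=O)COC(=O)n1ccnc1 | intermediate
13 | 4-(propan-2-yl)-1,3-dioxol-2-one | CC(C)C1=COC(=O)O1 | intermediate
14 | (3aR,5R,6aR,5′S,6′R)-spiro lactone, 6′-epimer of the target | C=C(C)[C@@H]1C[C@]2(C[C@H]3C(C)(C)OC(=O)[C@@]3(C)C2=O)C(=O)O[C@H]1C(=O)C(C)C | intermediate
15 | lithium enolate of 14 at C6′ (not isolated) | [Li+].C=C(C)[C@@H]1C[C@]2(C[C@H]3C(C)(C)OC(=O)[C@@]3(C)C2=O)C(=O)OC1=C([O-])C(C)C | intermediate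
16 | (3aR,5R,6aR,5′S,6′S)-3,3,6a-trimethyl-6′-(2-methylpropanoyl)-5′-(prop-1-en-2-yl)tetrahydrospiro[cyclopenta[c]furan-5,3′-oxane]-1,2′,6-trione | C=C(C)[C@@H]1C[C@]2(C[C@H]3C(C)(C)OC(=O)[C@@]3(C)C2=O)C(=O)O[C@@H]1C(=O)C(C)C | target

**Step count and risks**

Total: 9 steps. Longest linear sequence: 8 steps (steps 1 to 6, 8 and 9); step 7 is a one-step branch.

Steps most likely to fail:

1. Step 8 (proposed new method). What may go wrong: slow ionisation of the singly activated cyclopropane, capture of the zwitterion through oxygen instead of carbon, or loss of a proton from the π-allyl unit to a diene before the second ring bond forms. Fallback with known chemistry, making the same two bonds in separate operations: step 6 is stopped after the first alkylation and allylic bromide 9 is isolated. CsOAc in DMF should convert it into the allylic acetate F1. Its lithium enolate (LiN(SiMe3)2, THF, −78 °C) is carboxylated with CO2 on the convex face to the lithium carboxylate F2, which is alkylated in the same flask with 1-bromo-3-methylbutan-2-one to the keto ester F3. Pd(PPh3)4 and Cs2CO3 in THF should then close the ring by intramolecular Tsuji–Trost alkylation, and the route is rejoined at 14.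

2. Step 9. What may go wrong: poor facial selectivity in the protonation, or re-equilibration towards the trans epimer during work-up. Fallback by reagent control, setting out from 14: the enolate 15 is trapped with Me3SiCl as the silyl enol ether F4. F4 is protonated at −78 °C by a chiral Lewis-acid-assisted Brønsted acid (BINOL·SnCl4, the enantiomer matched to the required face), which should return to the route at 16.

3. Step 6. What may go wrong: the first alkylation taking place at the other CH2Br end of 8 (which would lead to a 2-methyl-2-vinylcyclopropane), or closure of the second enolate through oxygen instead of carbon. Fallback with unambiguous regiochemistry, setting out from 7: alkylation with prenyl bromide (LiN(SiMe3)2, THF) gives the prenyl ketone F5. Allylic oxidation with SeO2 (cat.) and t-BuOOH should give the (E)-allylic alcohol F6. CBr4/PPh3 converts it into 9, where the route is rejoined, and NaN(SiMe3)2 closes the cyclopropane as in step 6.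

**Further compounds**

F1 | step 8 | (2E)-2-methyl-4-[(3aR,6aR)-3,3,6a-trimethyl-1,6-dioxohexahydro-1H-cyclopenta[c]furan-5-yl]but-2-en-1-yl acetate (C5 epimers) | CC(=O)OC/C(C)=C/CC1C[C@H]2C(C)(C)OC(=O)[C@@]2(C)C1=O
F2 | step 8 | lithium (3aR,5R,6aR)-5-[(2E)-4-acetoxy-3-methylbut-2-en-1-yl]-3,3,6a-trimethyl-1,6-dioxohexahydro-1H-cyclopenta[c]furan-5-carboxylate | [Li+].CC(=O)OC/C(C)=C/C[C@]1(C[C@H]2C(C)(C)OC(=O)[C@@]2(C)C1=O)C(=O)[O-]
F3 | step 8 | 3-methyl-2-oxobutyl (3aR,5R,6aR)-5-[(2E)-4-acetoxy-3-methylbut-2-en-1-yl]-3,3,6a-trimethyl-1,6-dioxohexahydro-1H-cyclopenta[c]furan-5-carboxylate | CC(=O)OC/C(C)=C/C[C@]1(C[C@H]2C(C)(C)OC(=O)[C@@]2(C)C1=O)C(=O)OCC(=O)C(C)C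
F4 | step 9 | trimethylsilyl enol ether of 14 at C6′ | C=C(C)[C@@H]1C[C@]2(C[C@H]3C(C)(C)OC(=O)[C@@]3(C)C2=O)C(=O)OC1=C(O[Si](C)(C)C)C(C)C
F5 | step 6 | (3aR,6aR)-3,3,6a-trimethyl-5-(3-methylbut-2-en-1-yl)tetrahydro-1H-cyclopenta[c]furan-1,6(6aH)-dione (C5 epimers) | CC(C)=CCC1C[C@H]2C(C)(C)OC(=O)[C@@]2(C)C1=O
F6 | step 6 | (3aR,6aR)-5-[(2E)-4-hydroxy-3-methylbut-2-en-1-yl]-3,3,6a-trimethyltetrahydro-1H-cyclopenta[c]furan-1,6(6aH)-dione (C5 epimers) | OC/C(C)=C/CC1C[C@H]2C(C)(C)OC(=O)[C@@]2(C)C1=O
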